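No run here changes the partner: both were charged with 0.075 M, so a comparison of charges cannot give an order in partner.

| flask | substrate | partner | free catalyst | remark |
|---|---|---|---|---|
| alpha | 0.050 M | 0.075 M | 1.1 mM | the very flask that is asked about, followed so far |
| gamma | 0.025 M | 0.075 M | 1.1 mM | run made earlier |
| flask | 0.050 M | 0.0750 M | 1.1 mM |  |

alpha run (percent of the substrate charged)

| time / min | product / % |
|---|---|
| 2.00 | 0 |
| 6.00 | 1.1 |
| 10.0 | 3.2 |
| 15.0 | 4.1 |
| 25.0 | 11.3 |
| 30.0 | 13.4 |

gamma run (percent of the substrate charged)

| time / h | product / % |
|---|---|
| 0.200 | 4.0 |
| 0.333 | 8.6 |
| 0.500 | 13.7 |
| 0.833 | 24.7 |
| 1.50 | 41.7 |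
| 2.50 | 60.6 |

(readings scatter by 0.5 percentage points)

- apparent order in partner when 5.0 % of the substrate are converted (percent change of the rate of making product for one percent more partner charged)
- factor on the rate of making product when 5.0 % of the substrate are converted if free catalyst is charged twice over

- on the list of suspects stand: substrate + free catalyst <-> free catalyst + open intermediate; free catalyst + open intermediate <-> catalyst intermediate; partner + catalyst intermediate -> free catalyst + product
- no earlier run changes the charge of free catalyst; that part of a forecast is a guess
- what has left substrate counts as converted, also if it is not yet product
- no earlier run changes the charge of partner; that part of a forecast is a guess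

The bench rule takes a reagent in excess as constant and the other's curve as pseudo-first-order. Applied to the gamma run, it gives the product clock: the fall per hour in the logarithm of the share of substrate charged that is not yet product. The clock reads 0.392 /h from 0.500 h to 1.50 h, and 0.392 /h from there to 2.50 h.

The rule's border is a ratio of charges. With one partner spent per product, full conversion takes 33.3 % of the partner in gamma and 66.7 % in the flask, so partner drifts, and that drift is the missing variation. By the last gamma reading it stands near 79.8 % of its charge, while the two gamma readings of the clock agree. The scatter still leaves room, yet the reckoning here commits to an order near zero, and to a factor close to 2 for doubled catalyst, which no run tests.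

The flask tests the order harder than gamma, with more substrate per partner charged. From 13.4 % at 30.0 min, a steady clock, meaning order zero in partner, gives 60.5 % product at 2.50 h, while a clock scaled in proportion to mean [partner], meaning order one, gives 55.9 %. That gap of 4.6 percentage points is wider than the scatter of 0.5 points, so this is the reading to watch.

The forecast gives 0.3 and 1.9, calling its partner figure “a guess, leaning low”.

The flask gives an order of 0.072 and a factor of 1.97.

    substrate + free catalyst ⇌ free catalyst + open intermediate (K = 0.230, k = 0.250 /M/s)
    free catalyst + open intermediate ⇌ catalyst intermediate (K = 56.0 /M, k = 0.900 /M/s)
    partner + catalyst intermediate → free catalyst + product (k = 3.50 /M/s)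

The resting state of the catalyst in the flask is the free catalyst, at 98.4 % of its charge after 0.250 h. The steady clock's 60.5 % stands beside the flask's own state at 2.50 h: partner is down to 59.6 % of its charge, and product has reached 60.5 %.

The runs are simulated for substances that don't exist, noise included.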